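The numbers in the tables were generated by integration for substances that don't exist; the scatter is artificial.

The ratio of the alder plateau to the maple plateau is what you need before you charge this flask.

| flask | substrate | gas phase | remark | time |
|---|---|---|---|---|
| alder | 2.5 × 10⁻⁴ M | 0.048 mM (held) | run made earlier |  |
| maple | 0.0010 M | 0.048 mM (held) | run made earlier |  |
| flask | 5.0 × 10⁻⁴ M | 0.048 mM (held) |  | 8.0 min |

- alder (time / min: target / %): 0.500: 25.7; 1.50: 23.0; 3.00: 22.0; 5.00: 21.7; 6.00: 23.2
- maple (time / min: target / %): 1.33: 11.3; 2.50: 11.8; 4.00: 11.8; 5.00: 10.3; 6.00: 10.7

(scatter of a reading: 1 percentage point)

- the numbers in the tables scatter with a standard deviation of 1 percentage point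
- at the start none of the gas phase is in solution

1. amount of target at 8.0 min, in percent of the substrate charged
2. the change that raises the amount of target at 8.0 min, in percent of the substrate charged most ("none" if none brings more than 2 percentage points) (delta / gamma / none)
3. amount of target at 8.0 min, in percent of the substrate charged, after gamma

Alder's first reading stands above its later ones, so set it aside: the later alder readings average 22.5%, and the maple readings average 11.2%. Maple's charge is 4.00 times alder's, and dividing the logarithm of the plateau ratio by the logarithm of this charge ratio gives 0.504. I call this number the charge exponent, the power by which the plateau yield falls as the charge rises, all else held.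

This flask has twice alder's charge, so I reckon 15.9%. Leave the time as it is: alder's last two readings differ by 1.5 percentage points, with a scatter of 1 point, so the plateau shows no drift. The runs never varied the transfer coefficient, so the exponent cannot price that change. If the plateau follows charge over saturation, which is my assumption, doubling the saturation puts this flask at alder's ratio and gives 22.5%. That gain of 6.6 points is more than the margin.

The forecast gives 16.3%, chooses gamma and expects 27% after it, holding that “Doubling saturation doubles the capture-to-loss ratio”. My two yields are lower than its two; I too would try gamma, though I have no figure for the other change.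

The flask gives 16.3% and the choice is gamma, which gains 9 points and reaches 25.2%; doubling the transfer coefficient gains 7.2 points.

    gas phase ⇌ dissolved gas, rate k1*(csat - [dissolved gas]) (kL = 0.130 s⁻¹)
    substrate + dissolved gas → target (k = 4470 L mol⁻¹ s⁻¹)
    substrate → side product (k = 0.0946 s⁻¹)
    target ⇌ isomer of the product (K = 0.334, k = 0.0127 s⁻¹)
    target → over-reaction product (k = 1.31 × 10⁻⁵ s⁻¹)

Carried to the neighbour flask with 2.0 × 10⁻⁴ M of substrate, the charge exponent gives 25.1%, and that flask stands at 23.8%. In this flask at 0.0908 min, substrate passes faster into side product than, with dissolved gas, into target, by a selectivity factor of 5.0. At 8.00 min this flask holds 0% of substrate, the limiting reagent, with 78.2% of side product and 16.3% of target.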